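**Retrosynthetic overview**
1. Justin C (15) ⇐ benzyl ether 14 (hydrogenolysis) ⇐ diol 13 (acetylation) ⇐ imide-ester 12 (hydride reduction of both carbonyls).
2. Key disconnection: the central C8–C8' bond of 12, whose two carbons are both enolate (nucleophilic) α-carbons. It is made by Cu(II)-mediated oxidative heterocoupling of the imide enolate of 8 with the ester enolate of 9; one enolate is oxidised to an α-carbonyl radical/enolonium equivalent, and both stereocentres are set in this step.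
3. 8 ⇐ acid 5 + (S)-oxazolidinone 6; 5 ⇐ aldehyde 1 + Meldrum's acid 2 (one-pot reductive Knoevenagel).
4. No ring is formed: both arenes are bought and the oxazolidinone is only a removable auxiliary.

Assumption: 1, 6 and 9 are taken as catalogue compounds, and the facial sense of the oxidative coupling at the imide α-carbon is taken to follow the Evans alkylation model.

**Route**

Step 1
Reactants: 1 4-(benzyloxy)-3,5-dimethoxybenzaldehyde; 2 Meldrum's acid (2,2-dimethyl-1,3-dioxane-4,6-dione)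
Product: 5 3-[4-(benzyloxy)-3,5-dimethoxyphenyl]propanoic acid, via 5-[4-(benzyloxy)-3,5-dimethoxybenzylidene]-2,2-dimethyl-1,3-dioxane-4,6-dione 3 (not isolated), via 5-[4-(benzyloxy)-3,5-dimethoxybenzyl]-2,2-dimethyl-1,3-dioxane-4,6-dione 4 (not isolated)
Conditions: HCO2H/Et3N (5:2, TEAF), rt then 95–100 °C, 4 h
Reagents that add atoms: none
Why: Reductive Knoevenagel sequence (Knoevenagel condensation, formate hydride conjugate reduction of the alkylidene Meldrum's acid, then hydrolysis/decarboxylation) gives the 3-arylpropanoic acid in one pot without a metal catalyst, so the benzyl ether is not hydrogenolysed.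

Step 2
Reactants: 5 3-[4-(benzyloxy)-3,5-dimethoxyphenyl]propanoic acid; 6 (S)-4-benzyl-2-oxazolidinone
Product: 8 (4S)-4-benzyl-3-{3-[4-(benzyloxy)-3,5-dimethoxyphenyl]propanoyl}-1,3-oxazolidin-2-one, via 3-[4-(benzyloxy)-3,5-dimethoxyphenyl]propanoic pivalic anhydride 7 (not isolated)
Conditions: PivCl, Et3N, THF, −20 °C; then LiCl, 6, −20 °C → rt
Reagents that add atoms: none
Why: Mixed-anhydride N-acylation of the LiCl-activated oxazolidinone occurs at the unhindered acyl carbon of the pivalic anhydride (Evans auxiliary attachment).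

Step 3
Reactants: 8 (4S)-4-benzyl-3-{3-[4-(benzyloxy)-3,5-dimethoxyphenyl]propanoyl}-1,3-oxazolidin-2-one; 9 methyl 3-(3,4-dimethoxyphenyl)propanoate (1.5 equiv)
Product: 12 methyl (2R,3R)-3-{[(4S)-4-benzyl-2-oxo-1,3-oxazolidin-3-yl]carbonyl}-4-[4-(benzyloxy)-3,5-dimethoxyphenyl]-2-(3,4-dimethoxybenzyl)butanoate, via lithium (Z)-enolate of 8 10 (not isolated), via lithium enolate of 9 11 (not isolated)
Conditions: 8 + 9 added to LDA (2.6 equiv), THF, −78 °C, 30 min; then Cu(II) 2-ethylhexanoate (2.5 equiv), −78 °C → rt; chromatography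
Reagents that add atoms: none
Why: Oxidative enolate heterocoupling, in which Cu(II) oxidises one lithium enolate to an electrophilic α-carbonyl radical/enolonium equivalent that is captured by the other enolate; the chelated Z-imide enolate reacts on the face away from the auxiliary benzyl group (Evans alkylation sense, giving 3R), and the C2 centre is expected to form with only moderate anti (2R,3R) preference, so the minor C2 epimer and the two homodimers are removed by chromatography.

Step 4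
Reactants: 12 methyl (2R,3R)-3-{[(4S)-4-benzyl-2-oxo-1,3-oxazolidin-3-yl]carbonyl}-4-[4-(benzyloxy)-3,5-dimethoxyphenyl]-2-(3,4-dimethoxybenzyl)butanoate
Product: 13 (2R,3R)-2-[4-(benzyloxy)-3,5-dimethoxybenzyl]-3-(3,4-dimethoxybenzyl)butane-1,4-diol
Conditions: LiBH4 (5 equiv), MeOH (5 equiv), THF, 0 °C → rt
Reagents that add atoms: none
Why: Borohydride reduction cleaves the N-acyl oxazolidinone reductively and reduces the methyl ester to the primary alcohol under weakly basic conditions that leave both α-stereocentres, the benzyl ether and the aryl methyl ethers untouched.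

Step 5
Reactants: 13 (2R,3R)-2-[4-(benzyloxy)-3,5-dimethoxybenzyl]-3-(3,4-dimethoxybenzyl)butane-1,4-diol
Product: 14 (2R,3R)-2-[4-(benzyloxy)-3,5-dimethoxybenzyl]-3-(3,4-dimethoxybenzyl)butane-1,4-diyl diacetate
Conditions: Ac2O, pyridine, DMAP (cat.), CH2Cl2, 0 °C → rt
Reagents that add atoms: acetic anhydride CC(=O)OC(C)=O
Why: DMAP-catalysed O-acylation of the two primary alcohols is fast and clean while the phenol remains masked as its benzyl ether, so no phenolic acetate can form.

Step 6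
Reactants: 14 (2R,3R)-2-[4-(benzyloxy)-3,5-dimethoxybenzyl]-3-(3,4-dimethoxybenzyl)butane-1,4-diyl diacetate
Product: 15 Justin C, (2R,3R)-2-(3,4-dimethoxybenzyl)-3-(4-hydroxy-3,5-dimethoxybenzyl)butane-1,4-diyl diacetate
Conditions: H2 (1 atm), 10% Pd/C, EtOAc, rt
Reagents that add atoms: none
Why: Catalytic hydrogenolysis cleaves only the aryl benzyl ether under neutral conditions; the alkyl acetates, the aryl methyl ethers and the non-oxygenated benzylic CH2 groups are inert, and no stereocentre is touched.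

**Compound list**
1 | 4-(benzyloxy)-3,5-dimethoxybenzaldehyde | COc1cc(C=O)cc(OC)c1OCc1ccccc1 | starting material
2 | Meldrum's acid | CC1(C)OC(=O)CC(=O)O1 | starting material
3 | 5-[4-(benzyloxy)-3,5-dimethoxybenzylidene]-2,2-dimethyl-1,3-dioxane-4,6-dione | COc1cc(C=C2C(=O)OC(C)(C)OC2=O)cc(OC)c1OCc1ccccc1 | intermediate
4 | 5-[4-(benzyloxy)-3,5-dimethoxybenzyl]-2,2-dimethyl-1,3-dioxane-4,6-dione | COc1cc(CC2C(=O)OC(C)(C)OC2=O)cc(OC)c1OCc1ccccc1 | intermediate
5 | 3-[4-(benzyloxy)-3,5-dimethoxyphenyl]propanoic acid | COc1cc(CCC(=O)O)cc(OC)c1OCc1ccccc1 | intermediate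
6 | (S)-4-benzyl-2-oxazolidinone | O=C1N[C@@H](Cc2ccccc2)CO1 | starting material
7 | 3-[4-(benzyloxy)-3,5-dimethoxyphenyl]propanoic pivalic anhydride | COc1cc(CCC(=O)OC(=O)C(C)(C)C)cc(OC)c1OCc1ccccc1 | intermediate
8 | (4S)-4-benzyl-3-{3-[4-(benzyloxy)-3,5-dimethoxyphenyl]propanoyl}-1,3-oxazolidin-2-one | COc1cc(CCC(=O)N2[C@@H](Cc3ccccc3)COC2=O)cc(OC)c1OCc1ccccc1 | intermediate
9 | methyl 3-(3,4-dimethoxyphenyl)propanoate | COC(=O)CCc1ccc(OC)c(OC)c1 | starting material
10 | lithium (Z)-enolate of 8 | [Li]O/C(=C\Cc1cc(OC)c(OCc2ccccc2)c(OC)c1)N1[C@@H](Cc2ccccc2)COC1=O | intermediate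
11 | lithium enolate of 9 | [Li]OC(OC)=CCc1ccc(OC)c(OC)c1 | intermediate
12 | methyl (2R,3R)-3-{[(4S)-4-benzyl-2-oxo-1,3-oxazolidin-3-yl]carbonyl}-4-[4-(benzyloxy)-3,5-dimethoxyphenyl]-2-(3,4-dimethoxybenzyl)butanoate | COc1ccc(C[C@@H](C(=O)OC)[C@H](C(=O)N2[C@@H](Cc3ccccc3)COC2=O)Cc2cc(OC)c(OCc3ccccc3)c(OC)c2)cc1OC | intermediate
13 | (2R,3R)-2-[4-(benzyloxy)-3,5-dimethoxybenzyl]-3-(3,4-dimethoxybenzyl)butane-1,4-diol | COc1ccc(C[C@@H](CO)[C@H](CO)Cc2cc(OC)c(OCc3ccccc3)c(OC)c2)cc1OC | intermediate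
14 | (2R,3R)-2-[4-(benzyloxy)-3,5-dimethoxybenzyl]-3-(3,4-dimethoxybenzyl)butane-1,4-diyl diacetate | COc1ccc(C[C@@H](COC(C)=O)[C@H](COC(C)=O)Cc2cc(OC)c(OCc3ccccc3)c(OC)c2)cc1OC | intermediate
15 | Justin C | COc1ccc(C[C@@H](COC(C)=O)[C@H](COC(C)=O)Cc2cc(OC)c(O)c(OC)c2)cc1OC | target

**Totals**
Total step count: 6. Longest linear sequence: 6 (1 → 5 → 8 → 12 → 13 → 14 → 15).

**Three steps most likely to fail**

Step 3 (oxidative heterocoupling) is the riskiest: homocoupling competes and the selectivity at the ester α-carbon is not auxiliary-controlled. The fallback sets out from 8 and builds the two centres one after the other. The sodium enolate of 8 (NaHMDS, THF, −78 °C) is alkylated with tert-butyl bromoacetate to give tert-butyl (3R)-3-[4-(benzyloxy)-3,5-dimethoxybenzyl]-4-[(4S)-4-benzyl-2-oxo-1,3-oxazolidin-3-yl]-4-oxobutanoate F1. Selective imide reduction (LiBH4, H2O, Et2O, 0 °C) and acid-catalysed lactonisation (TsOH cat., toluene, 80 °C) give (R)-4-[4-(benzyloxy)-3,5-dimethoxybenzyl]dihydrofuran-2(3H)-one F2. Its lithium enolate (LiHMDS, THF/DMPU, −78 °C) is alkylated trans to the existing substituent with 3,4-dimethoxybenzyl bromide to give (3R,4R)-4-[4-(benzyloxy)-3,5-dimethoxybenzyl]-3-(3,4-dimethoxybenzyl)dihydrofuran-2(3H)-one F3. LiAlH4 in THF opens F3 to the diol, and the route is rejoined at 13.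

Step 4 (double reduction) may stall at the hindered ester or carry through C2-epimeric material from step 3. The fallback sets out from 12, including any C2 epimer present. The imide alone is reduced (LiBH4 1.1 equiv, H2O 1.1 equiv, Et2O, 0 °C) and the resulting γ-hydroxy ester closes to the lactone. Any cis lactone (3S,4R)-4-[4-(benzyloxy)-3,5-dimethoxybenzyl]-3-(3,4-dimethoxybenzyl)dihydrofuran-2(3H)-one F4 is equilibrated with DBU in toluene to the more stable trans lactone (3R,4R)-4-[4-(benzyloxy)-3,5-dimethoxybenzyl]-3-(3,4-dimethoxybenzyl)dihydrofuran-2(3H)-one F3. This makes the sequence stereoconvergent at the former ester α-carbon. LiAlH4 in THF then gives the diol, and the route is rejoined at 13.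

Step 1 (one-pot reductive Knoevenagel) may give incomplete decarboxylation or partial loss of the benzyl ether in hot formic acid. The fallback sets out from 1. Doebner–Knoevenagel condensation with malonic acid (pyridine, cat. piperidine, 90 °C) gives (E)-3-[4-(benzyloxy)-3,5-dimethoxyphenyl]prop-2-enoic acid F5. Chemoselective conjugate reduction that spares the benzyl ether (NiCl2·6H2O, NaBH4, MeOH, 0 °C) then rejoins the route at 5.

**Further compounds**
F1 | step 3 | tert-butyl (3R)-3-[4-(benzyloxy)-3,5-dimethoxybenzyl]-4-[(4S)-4-benzyl-2-oxo-1,3-oxazolidin-3-yl]-4-oxobutanoate | CC(C)(C)OC(=O)C[C@@H](Cc1cc(OC)c(OCc2ccccc2)c(OC)c1)C(=O)N1[C@@H](Cc2ccccc2)COC1=O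
F2 | step 3 | (R)-4-[4-(benzyloxy)-3,5-dimethoxybenzyl]dihydrofuran-2(3H)-one | O=C1C[C@@H](Cc2cc(OC)c(OCc3ccccc3)c(OC)c2)CO1
F3 | step 3 | (3R,4R)-4-[4-(benzyloxy)-3,5-dimethoxybenzyl]-3-(3,4-dimethoxybenzyl)dihydrofuran-2(3H)-one | COc1ccc(C[C@H]2C(=O)OC[C@@H]2Cc2cc(OC)c(OCc3ccccc3)c(OC)c2)cc1OC
F4 | step 4 | (3S,4R)-4-[4-(benzyloxy)-3,5-dimethoxybenzyl]-3-(3,4-dimethoxybenzyl)dihydrofuran-2(3H)-one | COc1ccc(C[C@@H]2C(=O)OC[C@@H]2Cc2cc(OC)c(OCc3ccccc3)c(OC)c2)cc1OC
F5 | step 1 | (E)-3-[4-(benzyloxy)-3,5-dimethoxyphenyl]prop-2-enoic acid | COc1cc(/C=C/C(=O)O)cc(OC)c1OCc1ccccc1
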